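**Plan**

- Retrosynthesis cuts the C4–C5 acyl–alkyl bond (ketone to thioester plus alkylzinc), the C13–ring A bond, the C11–C12 alkenyl–vinyl bond together with the C10 methyl (alkyne carbometalation), the C7–C8 sp3–sp3 bond, and the CH2–ring B bond of the difurylmethane.
- Forward, the C1–C4 piece is made first: ethyl 2-oxobutanoate is chlorinated, reduced by a ketoreductase, silylated and converted to the thioester. The two bought furans (ring A, the 2,4-disubstituted one; ring B, the 3-furyl one) are joined through the bridging carbon.
- The C5–C13 chain grows from the bromo alcohol: C7–C8 coupling to an alkyne, carboalumination/vinylation, hydroboration and coupling to ring A, then C5–OH to iodide to zinc. A Fukuyama coupling closes C4–C5 and desilylation ends the route; no ring is formed anywhere.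
- Stereochemistry: C2 (Cl) and C3 (OH) arise together in the enzymatic reduction. The feature that allows this is that C3 sits between the C4 carbonyl and C2: in the four-carbon precursor C3 is a ketone, so the C2–H between that ketone and chlorine is enolisable and the two C2 configurations interconvert while only one is reduced.
- C6 is bought with (S)-3-bromo-2-methylpropan-1-ol; the 10E alkene comes from syn carboalumination followed by couplings that retain geometry.

Key step: step 2

Remark: target atoms are numbered C1 (methyl on the chlorinated carbon) to C13 (CH2 on ring A). It is assumed that a commercial ketoreductase panel contains an enzyme selective for the (2S,3S) product, to be found by screening.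

**Route**

Step 1
Reactants: 1 ethyl 2-oxobutanoate
Product: 2 ethyl 3-chloro-2-oxobutanoate (racemic)
Conditions: SO2Cl2 (1.0 equiv), CH2Cl2, 0 °C → rt
Reagents that add atoms: sulfuryl chloride, O=S(=O)(Cl)Cl
Why: Electrophilic α-chlorination of a ketone through its enol; the keto ester can enolise only toward C3, and one equivalent of reagent should stop at the monochloride because the product enolises less readily in acid.

Step 2
Reactants: 2 ethyl 3-chloro-2-oxobutanoate (racemic)
Product: 3 ethyl (2S,3S)-3-chloro-2-hydroxybutanoate
Conditions: ketoreductase (panel enzyme selected for the (2S,3S) product), NADP+ (cat.), glucose dehydrogenase, D-glucose, potassium phosphate buffer pH 6.5–7.0 (kept by NaOH titration), DMSO (5% v/v), 30 °C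
Reagents that add atoms: none
Why: In the active site NADPH transfers hydride to one face of the C2 ketone of the bound (3S)-epimer of 2 while an active-site acid protonates the oxygen; the (3R)-epimer that is not accepted returns to the pool through the enol, because the C3–H lies between the ketone and chlorine and exchanges in neutral buffer. The closest known reaction type is the ketoreductase or yeast reduction of 3-chloro-2-oxoalkanoates and the enzymatic dynamic kinetic resolution of α-substituted β-keto esters. No ring and no skeletal bond is formed; only the carbinol C–H bond is made. The carbinol center (C2 of 3, C3 of the target) is set by the face of hydride delivery fixed by the enzyme pocket, and the chlorinated center (C3 of 3, C2 of the target) by the enzyme accepting only one epimer while enolisation keeps both in equilibrium. The step needs one of four stereoisomers and reduction of the ketone alone; the acidity of the C3–H should make epimerisation faster than reduction, the 1,2-dicarbonyl makes the ketone far more reactive than the ester, and once reduced the chlorinated carbon is no longer next to a ketone and is configurationally fixed. Glucose and glucose dehydrogenase recycle NADPH so that the reduction can run to completion.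

Step 3
Reactants: 3 ethyl (2S,3S)-3-chloro-2-hydroxybutanoate
Product: 4 ethyl (2S,3S)-3-chloro-2-[(triethylsilyl)oxy]butanoate
Conditions: Et3SiCl, imidazole, CH2Cl2, 0 °C → rt
Reagents that add atoms: chlorotriethylsilane, CC[Si](Cl)(CC)CC
Why: Silyl ether protection of a secondary alcohol; imidazole is too weak a base to close the chlorohydrin to an epoxide or to enolise the ester, so both stereocenters should be kept.

Step 4
Reactants: 4 ethyl (2S,3S)-3-chloro-2-[(triethylsilyl)oxy]butanoate
Product: 5 S-ethyl (2S,3S)-3-chloro-2-[(triethylsilyl)oxy]butanethioate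
Conditions: AlMe3, EtSH, CH2Cl2, 0 °C (forms Me2AlSEt); then 4, 0 °C → rt; aq. potassium sodium tartrate work-up
Reagents that add atoms: ethanethiol (delivered as Me2AlSEt), CCS
Why: Ester-to-thioester exchange with an aluminium thiolate: the Lewis acidic aluminium activates the ester carbonyl and transfers ethanethiolate without free base, which should spare the silyl ether, the secondary chloride and the α-stereocenter.

Step 5
Reactants: 6 3-bromofuran; 7 4-bromofuran-2-carbaldehyde
Product: 9 (4-bromofuran-2-yl)(furan-3-yl)methanol (racemic), via furan-3-yllithium 8 (not isolated)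
Conditions: n-BuLi, THF, −78 °C; then 7, −78 °C; then H2O
Reagents that add atoms: none
Why: Bromine–lithium exchange followed by 1,2-addition to the aldehyde, which at −78 °C should outrun both isomerisation to the 2-lithiofuran and exchange at the ring bromine of 7; the new carbinol center is racemic and is removed in step 6.

Step 6
Reactants: 9 (4-bromofuran-2-yl)(furan-3-yl)methanol
Product: 10 4-bromo-2-(furan-3-ylmethyl)furan
Conditions: Et3SiH (3 equiv), CF3CO2H, CH2Cl2, 0 °C
Reagents that add atoms: none
Why: Ionic hydrogenation: acid ionises the carbinol to a cation stabilised by both furans and triethylsilane traps it as the methylene, the excess silane and low temperature limiting furan oligomerisation.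

Step 7
Reactants: 11 (S)-3-bromo-2-methylpropan-1-ol
Product: 12 tert-butyl[(2S)-3-bromo-2-methylpropoxy]dimethylsilane
Conditions: t-BuMe2SiCl, imidazole, CH2Cl2, 0 °C → rt
Reagents that add atoms: tert-butyldimethylsilyl chloride, CC(C)(C)[Si](C)(C)Cl
Why: Silyl ether protection of the primary alcohol, needed before the Grignard coupling; the stereocenter is not involved.

Step 8
Reactants: 12 tert-butyl[(2S)-3-bromo-2-methylpropoxy]dimethylsilane; 13 (4-bromobut-1-yn-1-yl)trimethylsilane
Product: 15 tert-butyldimethyl{[(2R)-2-methyl-7-(trimethylsilyl)hept-6-yn-1-yl]oxy}silane, via [4-(trimethylsilyl)but-3-yn-1-yl]magnesium bromide 14 (not isolated)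
Conditions: 13, Mg turnings, THF, rt → 40 °C; then 12, Li2CuCl4 (5 mol %), THF/NMP, 0 °C → rt
Reagents that add atoms: none
Why: Li2CuCl4-catalysed sp3–sp3 cross-coupling of a primary alkyl bromide with a primary alkyl Grignard reagent forms C7–C8 without touching the β-stereocenter, the silyl ether or the silyl-capped alkyne (the descriptor changes from S to R only through the priority change).

Step 9
Reactants: 15 tert-butyldimethyl{[(2R)-2-methyl-7-(trimethylsilyl)hept-6-yn-1-yl]oxy}silane
Product: 16 tert-butyldimethyl{[(2R)-2-methylhept-6-yn-1-yl]oxy}silane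
Conditions: K2CO3, MeOH, rt
Reagents that add atoms: none
Why: Protodesilylation of an alkynylsilane by methoxide cleaves the C(sp)–Si bond and should leave the hindered O–Si bond of the silyl ether intact.

Step 10
Reactants: 16 tert-butyldimethyl{[(2R)-2-methylhept-6-yn-1-yl]oxy}silane
Product: 18 tert-butyl{[(2R,6E)-2,6-dimethylnona-6,8-dien-1-yl]oxy}dimethylsilane, via alkenyldimethylalane 17 (not isolated)
Conditions: AlMe3, Cp2ZrCl2 (25 mol %), CH2Cl2, 0 °C → rt; volatiles removed; then vinyl bromide, Pd(PPh3)4 (5 mol %), ZnCl2 (co-catalyst), THF, rt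
Reagents that add atoms: trimethylaluminium, C[Al](C)C; vinyl bromide, C=CBr
Why: Negishi zirconium-catalysed carboalumination adds methyl and aluminium syn across the terminal alkyne with methyl on the internal carbon, and the alkenylalane then undergoes palladium-catalysed Negishi coupling with vinyl bromide with retention, which fixes the E geometry of the future C10=C11 bond.

Step 11
Reactants: 18 tert-butyl{[(2R,6E)-2,6-dimethylnona-6,8-dien-1-yl]oxy}dimethylsilane; 10 4-bromo-2-(furan-3-ylmethyl)furan
Product: 20 tert-butyl({(2R,6E)-9-[5-(furan-3-ylmethyl)furan-3-yl]-2,6-dimethylnon-6-en-1-yl}oxy)dimethylsilane, via homoallylic 9-BBN borane 19 (not isolated)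
Conditions: 9-BBN, THF, 0 °C → rt; then 10, PdCl2(dppf) (5 mol %), aq. K3PO4, DMF, 60 °C
Reagents that add atoms: none
Why: Anti-Markovnikov hydroboration by 9-BBN at the monosubstituted end of the diene (the trisubstituted alkene is too hindered) gives a homoallylic borane that is joined to the bromofuran by B-alkyl Suzuki–Miyaura coupling; no stereocenter is made and the alkene geometry is untouched.

Step 12
Reactants: 20 tert-butyl({(2R,6E)-9-[5-(furan-3-ylmethyl)furan-3-yl]-2,6-dimethylnon-6-en-1-yl}oxy)dimethylsilane
Product: 21 (2R,6E)-9-[5-(furan-3-ylmethyl)furan-3-yl]-2,6-dimethylnon-6-en-1-ol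
Conditions: Bu4NF, THF, 0 °C → rt
Reagents that add atoms: none
Why: Fluoride-induced cleavage of the silyl ether, to which the furans and the alkene are inert.

Step 13
Reactants: 21 (2R,6E)-9-[5-(furan-3-ylmethyl)furan-3-yl]-2,6-dimethylnon-6-en-1-ol
Product: 22 2-(furan-3-ylmethyl)-4-[(3E,8R)-9-iodo-4,8-dimethylnon-3-en-1-yl]furan
Conditions: I2, PPh3, imidazole, CH2Cl2, 0 °C → rt, dark
Reagents that add atoms: iodine, II
Why: Appel-type iodination: the alcohol is activated as an alkoxyphosphonium salt and displaced by iodide at the primary carbon, so the neighbouring stereocenter is not involved and the buffered medium spares the furans.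

Step 14
Reactants: 22 2-(furan-3-ylmethyl)-4-[(3E,8R)-9-iodo-4,8-dimethylnon-3-en-1-yl]furan; 5 S-ethyl (2S,3S)-3-chloro-2-[(triethylsilyl)oxy]butanethioate
Product: 24 (2S,3S,6R,10E)-2-chloro-13-[5-(furan-3-ylmethyl)furan-3-yl]-6,10-dimethyl-3-[(triethylsilyl)oxy]tridec-10-en-4-one, via alkylzinc iodide 23 (not isolated)
Conditions: Zn dust (activated with BrCH2CH2Br and Me3SiCl), LiCl, THF, 40 °C; then 5, PdCl2(PPh3)2 (5 mol %), toluene/THF, rt
Reagents that add atoms: none
Why: Fukuyama coupling: zinc inserts into the primary C–I bond and the alkylzinc iodide transmetalates to the acylpalladium species formed by oxidative addition of zerovalent palladium into the C–S bond, giving the ketone without over-addition and under conditions too mild to enolise the α-silyloxy center or eliminate the β-chloride.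

Step 15
Reactants: 24 (2S,3S,6R,10E)-2-chloro-13-[5-(furan-3-ylmethyl)furan-3-yl]-6,10-dimethyl-3-[(triethylsilyl)oxy]tridec-10-en-4-one
Product: 25 (2S,3S,6R,10E)-2-chloro-13-[5-(furan-3-ylmethyl)furan-3-yl]-3-hydroxy-6,10-dimethyltridec-10-en-4-one
Conditions: HF·pyridine, pyridine, THF, 0 °C → rt
Reagents that add atoms: none
Why: Acidic fluoride desilylation of the triethylsilyl ether; the buffered reagent avoids the basic conditions that would close the chlorohydrin to an epoxide or eliminate HCl, and should be mild enough for both furans.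

**Compound list**

1 | ethyl 2-oxobutanoate | CCC(=O)C(=O)OCC | starting material
2 | ethyl 3-chloro-2-oxobutanoate (racemic) | CCOC(=O)C(=O)C(C)Cl | intermediate
3 | ethyl (2S,3S)-3-chloro-2-hydroxybutanoate | CCOC(=O)[C@H](O)[C@H](C)Cl | intermediate
4 | ethyl (2S,3S)-3-chloro-2-[(triethylsilyl)oxy]butanoate | CCOC(=O)[C@H](O[Si](CC)(CC)CC)[C@H](C)Cl | intermediate
5 | S-ethyl (2S,3S)-3-chloro-2-[(triethylsilyl)oxy]butanethioate | CCSC(=O)[C@H](O[Si](CC)(CC)CC)[C@H](C)Cl | intermediate
6 | 3-bromofuran | Brc1ccoc1 | starting material
7 | 4-bromofuran-2-carbaldehyde | O=Cc1cc(Br)co1 | starting material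
8 | furan-3-yllithium | [Li]c1ccoc1 | intermediate
9 | (4-bromofuran-2-yl)(furan-3-yl)methanol (racemic) | OC(c1cc(Br)co1)c1ccoc1 | intermediate
10 | 4-bromo-2-(furan-3-ylmethyl)furan | Brc1coc(Cc2ccoc2)c1 | intermediate
11 | (S)-3-bromo-2-methylpropan-1-ol | BrC[C@@H](C)CO | starting material
12 | tert-butyl[(2S)-3-bromo-2-methylpropoxy]dimethylsilane | BrC[C@@H](C)CO[Si](C)(C)C(C)(C)C | intermediate
13 | (4-bromobut-1-yn-1-yl)trimethylsilane | C[Si](C)(C)C#CCCBr | starting material
14 | [4-(trimethylsilyl)but-3-yn-1-yl]magnesium bromide | C[Si](C)(C)C#CCC[Mg]Br | intermediate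
15 | tert-butyldimethyl{[(2R)-2-methyl-7-(trimethylsilyl)hept-6-yn-1-yl]oxy}silane | C[Si](C)(C)C#CCCC[C@@H](C)CO[Si](C)(C)C(C)(C)C | intermediate
16 | tert-butyldimethyl{[(2R)-2-methylhept-6-yn-1-yl]oxy}silane | C#CCCC[C@@H](C)CO[Si](C)(C)C(C)(C)C | intermediate
17 | [(1E,6R)-7-{[tert-butyl(dimethyl)silyl]oxy}-2,6-dimethylhept-1-en-1-yl]dimethylalane | C[Al](C)/C=C(\C)CCC[C@@H](C)CO[Si](C)(C)C(C)(C)C | intermediate
18 | tert-butyl{[(2R,6E)-2,6-dimethylnona-6,8-dien-1-yl]oxy}dimethylsilane | C=C/C=C(\C)CCC[C@@H](C)CO[Si](C)(C)C(C)(C)C | intermediate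
19 | 9-[(3E,8R)-9-{[tert-butyl(dimethyl)silyl]oxy}-4,8-dimethylnon-3-en-1-yl]-9-borabicyclo[3.3.1]nonane | C/C(=C\CCB1C2CCCC1CCC2)CCC[C@@H](C)CO[Si](C)(C)C(C)(C)C | intermediate
20 | tert-butyl({(2R,6E)-9-[5-(furan-3-ylmethyl)furan-3-yl]-2,6-dimethylnon-6-en-1-yl}oxy)dimethylsilane | C/C(=C\CCc1coc(Cc2ccoc2)c1)CCC[C@@H](C)CO[Si](C)(C)C(C)(C)C | intermediate
21 | (2R,6E)-9-[5-(furan-3-ylmethyl)furan-3-yl]-2,6-dimethylnon-6-en-1-ol | C/C(=C\CCc1coc(Cc2ccoc2)c1)CCC[C@@H](C)CO | intermediate
22 | 2-(furan-3-ylmethyl)-4-[(3E,8R)-9-iodo-4,8-dimethylnon-3-en-1-yl]furan | C/C(=C\CCc1coc(Cc2ccoc2)c1)CCC[C@@H](C)CI | intermediate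
23 | {(2R,6E)-9-[5-(furan-3-ylmethyl)furan-3-yl]-2,6-dimethylnon-6-en-1-yl}zinc iodide | C/C(=C\CCc1coc(Cc2ccoc2)c1)CCC[C@@H](C)C[Zn]I | intermediate
24 | (2S,3S,6R,10E)-2-chloro-13-[5-(furan-3-ylmethyl)furan-3-yl]-6,10-dimethyl-3-[(triethylsilyl)oxy]tridec-10-en-4-one | C/C(=C\CCc1coc(Cc2ccoc2)c1)CCC[C@@H](C)CC(=O)[C@H](O[Si](CC)(CC)CC)[C@H](C)Cl | intermediate
25 | (2S,3S,6R,10E)-2-chloro-13-[5-(furan-3-ylmethyl)furan-3-yl]-3-hydroxy-6,10-dimethyltridec-10-en-4-one | C/C(=C\CCc1coc(Cc2ccoc2)c1)CCC[C@@H](C)CC(=O)[C@H](O)[C@H](C)Cl | target

**Step count and risks**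

Total step count: 15. Longest linear sequence: 9 steps (11 to 25, steps 7 to 15).

Steps most likely to fail:

Step 2. The enzyme may reduce both C3 epimers at similar rates, or epimerisation through the enol may lag behind reduction, so that diastereomers form; hydrolysis of the keto ester in buffer may also compete. The fallback builds the same chlorohydrin from the chiral pool by two inversions. It does not use compound 2: it sets out from commercial L-threonine (C[C@@H](O)[C@H](N)C(=O)O) and comes back to the route at compound 3. Diazotisation with NaNO2 and KBr in aqueous H2SO4 at −5 °C should give, with retention through the α-lactone, (2S,3R)-2-bromo-3-hydroxybutanoic acid F1. KOH in ethanol, then acidification, should close it with inversion at C2 to cis-(2R,3R)-3-methyloxirane-2-carboxylic acid F2. Dry HCl in Et2O at 0 °C should open the epoxide at C3, the carbon remote from the carboxyl group, with inversion to (2S,3S)-3-chloro-2-hydroxybutanoic acid F3. Fischer esterification (EtOH, cat. H2SO4) then gives 3.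

Step 14. Zinc insertion may stall or the alkylzinc may be protonated before transmetalation, and the acylpalladium intermediate may decarbonylate or lose HCl. The fallback replaces the acyl cross-coupling by addition of a Grignard reagent to a chelating amide. It sets out from compounds 4 and 22 and comes back at compound 24, leaving out thioester 5. Ester 4 is treated with MeNH(OMe)·HCl and AlMe3 in CH2Cl2 (0 °C → rt) to give (2S,3S)-3-chloro-N-methoxy-N-methyl-2-[(triethylsilyl)oxy]butanamide F4. Iodide 22 is converted with Mg turnings in Et2O into {(2R,6E)-9-[5-(furan-3-ylmethyl)furan-3-yl]-2,6-dimethylnon-6-en-1-yl}magnesium iodide F5. Addition of F5 to F4 in THF at −78 → −20 °C and a cold NH4Cl quench should release ketone 24 from the stable chelate.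

Step 11. Hydroboration may not stop cleanly at the terminal carbon of the conjugated diene, and oxidative addition into the electron-rich bromofuran may be slower than protodeboronation of the borane. The fallback moves the coupling to the C11–C12 bond, with an alkenyl iodide as the electrophile. It sets out from compounds 16 and 10 and comes back at compound 20, leaving out diene 18. Alkyne 16 is carboaluminated as in step 10 (through alane 17) and quenched with I2 in THF at −30 °C to give tert-butyl{[(2R,6E)-7-iodo-2,6-dimethylhept-6-en-1-yl]oxy}dimethylsilane F6. Bromide 10 is vinylated with vinylboronic acid pinacol ester, Pd(PPh3)4 and K2CO3 in dioxane/water at 80 °C to give 4-ethenyl-2-(furan-3-ylmethyl)furan F7. 9-BBN in THF converts F7 into 9-{2-[5-(furan-3-ylmethyl)furan-3-yl]ethyl}-9-borabicyclo[3.3.1]nonane F8. F8 is coupled with F6 (PdCl2(dppf), aq. K3PO4, DMF, rt) with retention of the alkene geometry to give 20.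

**Further compounds**

F1 | step 2 | (2S,3R)-2-bromo-3-hydroxybutanoic acid | C[C@@H](O)[C@H](Br)C(=O)O
F2 | step 2 | (2R,3R)-3-methyloxirane-2-carboxylic acid | C[C@H]1O[C@H]1C(=O)O
F3 | step 2 | (2S,3S)-3-chloro-2-hydroxybutanoic acid | OC(=O)[C@H](O)[C@H](C)Cl
F4 | step 14 | (2S,3S)-3-chloro-N-methoxy-N-methyl-2-[(triethylsilyl)oxy]butanamide | CON(C)C(=O)[C@H](O[Si](CC)(CC)CC)[C@H](C)Cl
F5 | step 14 | {(2R,6E)-9-[5-(furan-3-ylmethyl)furan-3-yl]-2,6-dimethylnon-6-en-1-yl}magnesium iodide | C/C(=C\CCc1coc(Cc2ccoc2)c1)CCC[C@@H](C)C[Mg]I
F6 | step 11 | tert-butyl{[(2R,6E)-7-iodo-2,6-dimethylhept-6-en-1-yl]oxy}dimethylsilane | I/C=C(\C)CCC[C@@H](C)CO[Si](C)(C)C(C)(C)C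
F7 | step 11 | 4-ethenyl-2-(furan-3-ylmethyl)furan | C=Cc1coc(Cc2ccoc2)c1
F8 | step 11 | 9-{2-[5-(furan-3-ylmethyl)furan-3-yl]ethyl}-9-borabicyclo[3.3.1]nonane | C(Cc1coc(Cc2ccoc2)c1)B1C2CCCC1CCC2
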